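**Retrosynthetic overview**

1. Target 11 ⇐ 3-ketone 10 (hydride delivered along the equatorial path gives the axial 3-OH) ⇐ 19-acetate 9 ⇐ dihydroxy acid 8.
2. 8 ⇐ lactol 7 by a redox-neutral radical isomerisation: the C15 acetal carbon becomes the carboxyl group, the C16–O bond is cut and C16 becomes the methyl group, with 13E carried over from the ring.
3. 7 ⇐ 15,16-olide 6 ⇐ (Z)-ene-1,4-diol 5 by regioselective oxidative lactonisation (new C15–O bond; the carbonyl moves from C16 to C15) ⇐ 16,15-olide 4.
4. 4 ⇐ andrographolide 1 by SN2′ hydride removal of the C14 oxygen and migration of the exocyclic alkene into ring B.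
5. Ring order: the trans-decalin (rings A and B) with C4, C5, C9 and C10 is taken intact from 1. Only the five-membered oxygen ring is opened (step 4), closed again on C15 (step 5) and opened for good (step 7).

Assumption: andrographolide (about 98 %, bulk extract of Andrographis paniculata) counts as a cheap commercial starting material. Labdane numbering is used (C19 = oxygenated C4 substituent cis to the C10 methyl; side chain C11–C16, C15 = carboxyl carbon of the target). The target has the ring configuration of 1 at C4, C5, C9 and C10 and the opposite configuration at C3.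

**Route**

Step 1
Reactants: 1 andrographolide
Product: 2 3,14,19-tri-O-acetylandrographolide
Conditions: Ac2O (6 equiv), pyridine, DMAP (5 mol%), CH2Cl2, 0 °C to rt
Reagents that add atoms: acetic anhydride, CC(=O)OC(C)=O
Why: Base-promoted O-acylation esterifies all three hydroxyls, which turns the C14 oxygen into the leaving group for step 2 and masks C3 and C19; no stereocentre is touched.

Step 2
Reactants: 2 3,14,19-tri-O-acetylandrographolide
Product: 3 (3R,4R,5S,9R,10S)-3,19-diacetoxylabda-8(17),13-dien-16,15-olide
Conditions: NaBH4 (1.5 equiv), THF/MeOH 10:1, −10 to 0 °C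
Reagents that add atoms: none
Why: SN2′ reduction of a Morita–Baylis–Hillman-type allylic acetate: hydride adds in conjugate fashion to C12 of the α-alkylidene lactone and the enolate expels the C14 acetate (E1cB), so the double bond moves into the lactone ring as the butenolide; the C14 stereocentre is removed on purpose and the isolated alkene and hindered acetates do not react.

Step 3
Reactants: 3 (3R,4R,5S,9R,10S)-3,19-diacetoxylabda-8(17),13-dien-16,15-olide
Product: 4 (3R,4R,5S,9R,10S)-3,19-diacetoxylabda-7,13-dien-16,15-olide
Conditions: Co(salen)Cl (trivalent cobalt; salen = (R,R)-N,N′-bis(3,5-di-tert-butylsalicylidene)cyclohexane-1,2-diaminate, 5 mol%), PhSiH3 (5 mol%), benzene, rt, argon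
Reagents that add atoms: none
Why: Metal-hydride hydrogen-atom-transfer alkene isomerisation: the cobalt hydride gives H• to C17 and the tertiary C8 radical returns H• from the accessible C7 methylene and not from the shielded tertiary C9–H, so the trisubstituted 7-ene forms under kinetic control; the conjugated butenolide alkene is inert and C9 keeps its configuration.

Step 4
Reactants: 4 (3R,4R,5S,9R,10S)-3,19-diacetoxylabda-7,13-dien-16,15-olide
Product: 5 (3R,4R,5S,9R,10S,13Z)-labda-7,13-diene-3,15,16,19-tetraol
Conditions: LiAlH4 (4 equiv), THF, −20 to 0 °C; NaOH (aq) work-up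
Reagents that add atoms: none
Why: Hydride reduction of esters: 1,2-reduction opens the unsaturated lactone to the ene-1,4-diol, whose Z geometry is fixed by the former ring, and both acetates are cleaved in the same operation.

Step 5
Reactants: 5 (3R,4R,5S,9R,10S,13Z)-labda-7,13-diene-3,15,16,19-tetraol
Product: 6 (3R,4R,5S,9R,10S)-3,19-dihydroxylabda-7,13-dien-15,16-olide
Conditions: MnO2 (activated, 25 equiv), EtOAc, rt
Reagents that add atoms: none
Why: Chemoselective allylic oxidation with oxidative lactonisation: MnO2 leaves the saturated C3 and C19 hydroxyls alone and attacks first the C15 carbinol, which is less hindered and whose developing radical is stabilised at the fully substituted C13; O16 then closes onto C15 (new C15–O bond) and the ring is oxidised on to the lactone, so the carbonyl ends at C15 instead of C16.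

Step 6
Reactants: 6 (3R,4R,5S,9R,10S)-3,19-dihydroxylabda-7,13-dien-15,16-olide
Product: 7 (3R,4R,5S,9R,10S)-15,16-epoxylabda-7,13-diene-3,15,19-triol (lactol, both C15 epimers)
Conditions: i-Bu2AlH (3.5 equiv), THF/CH2Cl2, −78 °C; KNaC4H4O6 (aq), pH 7–8
Reagents that add atoms: none
Why: Partial 1,2-reduction of a lactone: the tetrahedral aluminium hemiacetal survives at −78 °C and gives the lactol on neutral work-up (acid is avoided because the lactol aromatises to the furan); the new C15 centre forms as both epimers and is destroyed in step 7.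

Step 7
Reactants: 7 (3R,4R,5S,9R,10S)-15,16-epoxylabda-7,13-diene-3,15,19-triol
Product: 8 (3R,4R,5S,9R,10S,13E)-3,19-dihydroxylabda-7,13-dien-15-oic acid
Conditions: HSCH2CO2Me (20 mol%), VA-044 (2,2′-azobis[2-(2-imidazolin-2-yl)propane] dihydrochloride, 10 mol% in two portions), degassed MeCN/phosphate buffer pH 7.4 (1:1), 45 °C; then pH 4, extraction
Reagents that add atoms: none
Why: Proposed new method: thiol-catalysed radical-chain redox isomerisation of an unsaturated γ-lactol to an enoic acid — the electrophilic thiyl radical abstracts the hydridic C15–H (allylic and flanked by two oxygens), the radical undergoes β-scission of the ring O–C16 bond to form the carboxyl C=O and a C16 allyl radical conjugated with it, and this radical takes H from the thiol at the primary terminus C16 to give the methyl group and a new thiyl radical; the 13E geometry (C16 cis to C15) is carried over from the ring as long as H transfer outpaces rotation of the allyl radical, and the closest known reaction type is the thiol-catalysed (polarity-reversal) radical redox rearrangement of cyclic benzylidene acetals to benzoate esters.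

Step 8
Reactants: 8 (3R,4R,5S,9R,10S,13E)-3,19-dihydroxylabda-7,13-dien-15-oic acid
Product: 9 (3R,4R,5S,9R,10S,13E)-19-acetoxy-3-hydroxylabda-7,13-dien-15-oic acid
Conditions: Ac2O (2.2 equiv), pyridine, CH2Cl2, −20 to 0 °C; then NaHCO3 (aq)/THF
Reagents that add atoms: acetic anhydride, CC(=O)OC(C)=O
Why: Kinetic differentiation in O-acylation: the primary C19 hydroxyl reacts much faster than the secondary C3 hydroxyl next to the quaternary C4, and the mixed anhydride formed at the carboxyl group is hydrolysed in the bicarbonate work-up.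

Step 9
Reactants: 9 (3R,4R,5S,9R,10S,13E)-19-acetoxy-3-hydroxylabda-7,13-dien-15-oic acid
Product: 10 (4R,5S,9R,10S,13E)-19-acetoxy-3-oxolabda-7,13-dien-15-oic acid
Conditions: Dess–Martin periodinane (1.5 equiv), NaHCO3, CH2Cl2, 0 °C to rt
Reagents that add atoms: none
Why: Dess–Martin oxidation of the secondary alcohol under buffered conditions; C4 is quaternary, so neither epimerisation nor β-elimination is possible, and the acetate blocks retro-aldol loss of C19.

Step 10
Reactants: 10 (4R,5S,9R,10S,13E)-19-acetoxy-3-oxolabda-7,13-dien-15-oic acid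
Product: 11 (3S,4R,5S,9R,10S,13E)-19-acetoxy-3-hydroxylabda-7,13-dien-15-oic acid (target)
Conditions: LiBH(s-Bu)3 (2.5 equiv), THF, −78 °C, 1 h; NH4Cl (aq)
Reagents that add atoms: none
Why: Diastereoselective ketone reduction with a bulky trialkylborohydride: the reagent approaches C3 along the equatorial path because the axial path is blocked by the axial hydrogens at C1 and C5, so hydride ends up equatorial and the hydroxyl axial (3S), trans to C19 and to the C10 methyl; the acid is protected in situ as its lithium salt and the hindered enoate and the acetate do not react at −78 °C.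

**Compound list**

1 | andrographolide, (3R,4R,5S,9R,10S,12E,14S)-3,14,19-trihydroxylabda-8(17),12-dien-16,15-olide; 3-OH equatorial and cis to C19 | OC[C@@]1(C)[C@H]2CCC(=C)[C@@H](C/C=C3/C(=O)OC[C@H]3O)[C@]2(C)CC[C@H]1O | starting material
2 | 3,14,19-tri-O-acetylandrographolide | CC(=O)OC[C@@]1(C)[C@H]2CCC(=C)[C@@H](C/C=C3/C(=O)OC[C@H]3OC(C)=O)[C@]2(C)CC[C@H]1OC(C)=O | intermediate
3 | (3R,4R,5S,9R,10S)-3,19-diacetoxylabda-8(17),13-dien-16,15-olide (α-substituted butenolide, carbonyl at C16) | CC(=O)OC[C@@]1(C)[C@H]2CCC(=C)[C@@H](CCC3=CCOC3=O)[C@]2(C)CC[C@H]1OC(C)=O | intermediate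
4 | (3R,4R,5S,9R,10S)-3,19-diacetoxylabda-7,13-dien-16,15-olide | CC(=O)OC[C@@]1(C)[C@H]2CC=C(C)[C@@H](CCC3=CCOC3=O)[C@]2(C)CC[C@H]1OC(C)=O | intermediate
5 | (3R,4R,5S,9R,10S,13Z)-labda-7,13-diene-3,15,16,19-tetraol | OC[C@@]1(C)[C@H]2CC=C(C)[C@@H](CC/C(CO)=C/CO)[C@]2(C)CC[C@H]1O | intermediate
6 | (3R,4R,5S,9R,10S)-3,19-dihydroxylabda-7,13-dien-15,16-olide (β-substituted butenolide, carbonyl at C15) | OC[C@@]1(C)[C@H]2CC=C(C)[C@@H](CCC3=CC(=O)OC3)[C@]2(C)CC[C@H]1O | intermediate
7 | (3R,4R,5S,9R,10S)-15,16-epoxylabda-7,13-diene-3,15,19-triol (C15 lactol, both epimers) | OC[C@@]1(C)[C@H]2CC=C(C)[C@@H](CCC3=CC(O)OC3)[C@]2(C)CC[C@H]1O | intermediate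
8 | (3R,4R,5S,9R,10S,13E)-3,19-dihydroxylabda-7,13-dien-15-oic acid | OC[C@@]1(C)[C@H]2CC=C(C)[C@@H](CC/C(C)=C/C(=O)O)[C@]2(C)CC[C@H]1O | intermediate
9 | (3R,4R,5S,9R,10S,13E)-19-acetoxy-3-hydroxylabda-7,13-dien-15-oic acid (3-OH equatorial) | CC(=O)OC[C@@]1(C)[C@H]2CC=C(C)[C@@H](CC/C(C)=C/C(=O)O)[C@]2(C)CC[C@H]1O | intermediate
10 | (4R,5S,9R,10S,13E)-19-acetoxy-3-oxolabda-7,13-dien-15-oic acid | CC(=O)OC[C@@]1(C)[C@H]2CC=C(C)[C@@H](CC/C(C)=C/C(=O)O)[C@]2(C)CCC1=O | intermediate
11 | (3S,4R,5S,9R,10S,13E)-19-acetoxy-3-hydroxylabda-7,13-dien-15-oic acid (3-OH axial, trans to C19 and C20) | CC(=O)OC[C@@]1(C)[C@H]2CC=C(C)[C@@H](CC/C(C)=C/C(=O)O)[C@]2(C)CC[C@@H]1O | target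

**Step count and risks**

Total steps: 10. Longest linear sequence: 10 (fully linear from 1).

The three steps most likely to fail:

Step 7, the proposed new isomerisation. Risks are abstraction of a C16–H instead of C15–H (this leads to the regioisomeric acid), H return at C14 (deconjugated exo-methylene acid), loss of water from 7 to the furan, and partial E/Z scrambling. The fallback uses known chemistry; it sets out from 6 and comes back at 8, so it also replaces step 6. PhSeNa (from PhSeH and NaH, THF/HMPA, 18-crown-6, 60 °C) opens the lactone by SN2 attack at the allylic C16 and gives (3R,4R,5S,9R,10S,13Z)-3,19-dihydroxy-16-(phenylselanyl)labda-7,13-dien-15-oic acid F3. Radical deselenation with Bu3SnH and AIBN in benzene at 80 °C then puts hydrogen on C16 and gives 8.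

Step 5, regio- and chemoselectivity of the oxidative lactonisation. Oxidation at C16 would return the 16,15-olide series. The fallback sets out from 4 and comes back at 6, so it also replaces step 4, and places the C15 oxygen by catalyst-controlled C–H functionalisation instead of alcohol oxidation. i-Bu2AlH (excess, −78 to −20 °C) followed by dilute HCl reduces the butenolide, cleaves the acetates and dehydrates the lactol to the furan (3R,4R,5S,9R,10S)-15,16-epoxylabda-7,13(16),14-triene-3,19-diol F1. Iridium-catalysed C–H borylation at the less hindered furan α-carbon ([Ir(OMe)(cod)]2, monovalent iridium, 4,4′-di-tert-butyl-2,2′-bipyridine, HBpin to mask the hydroxyls, then B2pin2, THF, rt, methanol quench) gives the 15-(4,4,5,5-tetramethyl-1,3,2-dioxaborolan-2-yl) derivative of that furan F2. Oxidation with NaBO3·4H2O in THF/water and tautomerisation of the 2-hydroxyfuran give 6.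

Step 3, regiochemistry of the alkene shift (the 8(9)-ene or unchanged 3 may dominate). The fallback sets out from 3 and comes back at 4 and uses a cationic instead of a radical pathway. p-TsOH·H2O (10 mol%) in benzene at 60 °C protonates the exocyclic alkene to the C8 tertiary cation, which loses H7; the reaction is stopped at partial conversion, 4 is separated from the 8(9)-ene on AgNO3-impregnated silica and 3 is recycled. This fallback makes no new compound (F0).

**Further compounds**

F0 | step 3 | none | none
F1 | step 5 | (3R,4R,5S,9R,10S)-15,16-epoxylabda-7,13(16),14-triene-3,19-diol | OC[C@@]1(C)[C@H]2CC=C(C)[C@@H](CCc3ccoc3)[C@]2(C)CC[C@H]1O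
F2 | step 5 | (3R,4R,5S,9R,10S)-15-(4,4,5,5-tetramethyl-1,3,2-dioxaborolan-2-yl)-15,16-epoxylabda-7,13(16),14-triene-3,19-diol | OC[C@@]1(C)[C@H]2CC=C(C)[C@@H](CCc3coc(B4OC(C)(C)C(C)(C)O4)c3)[C@]2(C)CC[C@H]1O
F3 | step 7 | (3R,4R,5S,9R,10S,13Z)-3,19-dihydroxy-16-(phenylselanyl)labda-7,13-dien-15-oic acid | OC[C@@]1(C)[C@H]2CC=C(C)[C@@H](CC/C(C[Se]c3ccccc3)=C/C(=O)O)[C@]2(C)CC[C@H]1O
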